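Readings and results stem from a simulated flask for an exercise; scatter was added.

The over-reaction product took up what the starting material lost: in Wednesday's run it read 73% at 3.00 h, against 0% of target.

| flask | starting material | second substrate | reagent | free catalyst | added ligand | remark | time |
|---|---|---|---|---|---|---|---|
| Monday's | 0.050 M | 0.10 M | 0.060 M | 65 µM | 85 µM | run made earlier |  |
| Wednesday's | 0.050 M | 0.10 M | 0.060 M | 120 µM | 85 µM | run made earlier |  |
| green | 0.050 M | 0.100 M | 0.0600 M | 100 µM | 85 µM |  | 3.0 h |
| teal | 0.050 M | 0.100 M | 0.0600 M | 50 µM | 85 µM |  | 3.0 h |

| run | time / h | starting material / % | target / % | over-reaction product / % | catalyst intermediate A / % |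
|---|---|---|---|---|---|
| Monday's | 0.417 | 85 | 5 | 12 | 0 |
| Monday's | 1.00 | 70 | 5 | 27 | 0 |
| Monday's | 2.00 | 50 | 1 | 48 | 1 |
| Monday's | 3.00 | 38 | 0 | 58 | 0 |
| Wednesday's | 0.250 | 70 | 11 | 17 | 0 |
| Wednesday's | 0.500 | 52 | 6 | 40 | 2 |
| Wednesday's | 1.33 | 30 | 0 | 72 | 0 |
| Wednesday's | 3.00 | 30 | 0 | 73 | 0 |

(readings scatter by 2 percentage points)

1. which of these there is most of at the end, counted by the starting material in it, green (catalyst intermediate A / starting material / over-reaction product / target)
2. which of these there is most of at the end, counted by the starting material in it, teal (catalyst intermediate A / starting material / over-reaction product / target)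
3. the largest of these amounts at the end, in percent of the starting material charged, green
4. the largest of these amounts at the end, in percent of the starting material charged, teal

- the analysis behind the earlier runs scatters by 2 percentage points, standard deviation

I counted half-lives. Two times mattered: the half-life of the starting material and the run of 3.0 h. Their ratio is the count of half-lives a flask gets.

From the first readings I took a pseudo-first-order constant of 0.390 h⁻¹ for Monday's run and 1.43 h⁻¹ for Wednesday's. Both carry the scatter of the readings. So the apparent order in catalyst was 2.12.

Wednesday's starting material read 30% at 1.33 h and 30% at 3.00 h, so that run had stopped. Green and teal have its charges of starting material, second substrate and reagent, so I assumed the same stop. Reaching it takes 1.74 half-lives.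

The half-life came to 0.715 h in green. At the teal catalyst charge, the half-life of the starting material came to 3.10 h. Green got 4.20 half-lives, more than the stop asks, so I put green at the stop. Teal got 0.968, fewer than the stop asks, so I reckoned teal still running, with 51.1% of its starting material left.

The forecast gave over-reaction product at 72% (range 67% to 77%) for green. For teal it gave starting material at 56% (range 47% to 74%), “with slight slowing”, a higher figure than mine.

Green ended with over-reaction product at 72.7%, and teal with starting material at 53.0%.

    reagent + catalyst intermediate B → free catalyst + second product (k = 10.3 M⁻¹ s⁻¹)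
    reagent + catalyst intermediate A → free catalyst + target (k = 91.5 M⁻¹ s⁻¹)
    starting material + free catalyst ⇌ catalyst intermediate A (K = 26.0 M⁻¹, k = 25.0 M⁻¹ s⁻¹)
    free catalyst + added ligand ⇌ idle complex, settled at all times (K = 3.18 × 10⁵ M⁻¹)
    target → over-reaction product (k = 0.00260 s⁻¹)
    second substrate + free catalyst ⇌ catalyst intermediate B (K = 15.0 M⁻¹, k = 1650 M⁻¹ s⁻¹)

In green at 3.00 h, the reagent, the limiting reagent, stood at 0.49% of its charge. The teal half-life puts the stop at 5.38 h, later than the end of the teal run but earlier than 30.0 h. Left that long, teal held 73.3% of over-reaction product.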